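**Retrosynthetic overview**

- Locants follow benzo[7]annulene numbering. Ring A is C1–C4, C4a, C9a (enone, C2=O). Ring B is C4a, C5–C9, C9a. The enabling feature is that C6 and C7 are neighbours inside ring B and both carry oxygen (the trans-diester). Both can therefore be former aldehyde carbons, and C6–C7 is a union of two acceptor carbons. A reductive pinacol closure of a monocyclic 1,7-dialdehyde gives ring B, the diol and both carbinol stereocentres in one operation.
- After the closure only adjustments remain: C9 methylidene to C8=C9 by hydrogen-atom-transfer isomerisation, two angelates, and the C2 ketone by oxidation of the only allylic CH2.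
- The dialdehyde comes from a diol. The diol comes from a formaldehyde-ene reaction at the isopropenyl group (adds C7) and an Ireland–Claisen rearrangement of the isobutyrate of (1S,4R)-p-mentha-2,8-dien-1-ol. The rearrangement makes C4a–C5 and the quaternary C5, sets C4a cis to C9a, and moves the ring alkene to C3=C4.
- Ring order: ring A comes with the terpene starting material. Ring B is the only ring made and is closed last.

Key step: step 6

Remarks:
- In the starting dienol the hydroxyl and the isopropenyl group lie on the same ring face.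
- The dienol, isobutyryl chloride, paraformaldehyde and angelic anhydride are taken as commercial.
- Cp2TiPh is used as a THF stock solution made beforehand from Cp2TiCl2, i-PrMgCl and PhMgBr.

Step 1
Reactants: 1 (1S,4R)-p-mentha-2,8-dien-1-ol; 2 isobutyryl chloride
Product: 4 (1S,4R)-1-methyl-4-(prop-1-en-2-yl)cyclohex-2-en-1-yl 2-methylpropanoate, via lithium alkoxide 3 (not isolated)
Conditions: n-BuLi (1.05 equiv), THF, −78 °C; then 2, −78 to 0 °C
Reagents that add atoms: isobutyryl chloride CC(C)C(=O)Cl
Why: Acylation of a preformed lithium alkoxide with an acid chloride (base-mediated esterification) works on hindered tertiary alcohols and avoids acid, which would ionise the tertiary allylic C–O bond; no stereocentre is touched.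

Step 2
Reactants: 4 (1S,4R)-1-methyl-4-(prop-1-en-2-yl)cyclohex-2-en-1-yl 2-methylpropanoate
Product: 8 2-methyl-2-[(1S,6R)-3-methyl-6-(prop-1-en-2-yl)cyclohex-2-en-1-yl]propanoic acid, via lithium enolate 5 (not isolated), via silyl ketene acetal 6 (not isolated), via trimethylsilyl ester 7 (not isolated)
Conditions: LiN(i-Pr)2, THF, −78 °C; Me3SiCl; −78 °C to rt, then 60 °C; 1 M aq. HCl
Reagents that add atoms: none
Why: Ireland–Claisen rearrangement: the [3,3] shift of 6 is suprafacial on the cyclohexenyl unit, so the new bond forms on the face that carried the ester oxygen, which is also the face of the isopropenyl group; this sets the cis-1,2 relation (C4a), builds the quaternary CMe2 carbon and moves the ring alkene next to the methyl group.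

Step 3
Reactants: 8 2-methyl-2-[(1S,6R)-3-methyl-6-(prop-1-en-2-yl)cyclohex-2-en-1-yl]propanoic acid
Product: 9 2-methyl-2-[(1S,6R)-3-methyl-6-(prop-1-en-2-yl)cyclohex-2-en-1-yl]propan-1-ol
Conditions: LiAlH4, Et2O, 0 °C to reflux; aqueous work-up
Reagents that add atoms: none
Why: Hydride reduction of a carboxylic acid to the primary alcohol is reliable even next to a quaternary carbon, and the isolated alkenes are inert.

Step 4
Reactants: 9 2-methyl-2-[(1S,6R)-3-methyl-6-(prop-1-en-2-yl)cyclohex-2-en-1-yl]propan-1-ol; 10 formaldehyde (as paraformaldehyde)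
Product: 11 3-[(1R,2S)-2-(1-hydroxy-2-methylpropan-2-yl)-4-methylcyclohex-3-en-1-yl]but-3-en-1-ol
Conditions: (CH2O)n (1.2 equiv), Me2AlCl (3 equiv), CH2Cl2, −78 to 0 °C
Reagents that add atoms: formaldehyde C=O
Why: Lewis-acid-promoted carbonyl-ene reaction: the 1,1-disubstituted isopropenyl group is the best ene donor, the trisubstituted ring alkene is shielded by the neighbouring quaternary carbon, the hydrogen comes from the methyl group so a new methylidene results, and no stereocentre is formed.

Step 5
Reactants: 11 3-[(1R,2S)-2-(1-hydroxy-2-methylpropan-2-yl)-4-methylcyclohex-3-en-1-yl]but-3-en-1-ol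
Product: 12 3-[(1R,2S)-4-methyl-2-(2-methyl-1-oxopropan-2-yl)cyclohex-3-en-1-yl]but-3-enal
Conditions: Dess–Martin periodinane (2.4 equiv), pyridine, CH2Cl2, 0 °C; used at once
Reagents that add atoms: none
Why: Dess–Martin oxidation turns both primary alcohols into aldehydes under buffered, non-enolising conditions that keep the β,γ-unsaturated aldehyde out of conjugation.

Step 6
Reactants: 12 3-[(1R,2S)-4-methyl-2-(2-methyl-1-oxopropan-2-yl)cyclohex-3-en-1-yl]but-3-enal
Product: 14 (4aS,6R,7R,9aR)-3,5,5-trimethyl-9-methylidene-2,4a,5,6,7,8,9,9a-octahydro-1H-benzo[7]annulene-6,7-diol, via titanium pinacolate 13 (not isolated)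
Conditions: Cp2TiPh (2.4 equiv), THF, −20 °C to rt, slow addition of 12 (0.005 M); then H2O
Reagents that add atoms: none
Why: Each aldehyde accepts one electron from a trivalent titanium centre, and the two titanium-bound ketyl carbons C6 and C7, both acceptor carbons before reduction, combine to pinacolate 13, which water cleaves to 14; the closest known reaction type is the titanium-mediated intramolecular pinacol coupling of dialdehydes (McMurry-type diol cyclisation), of which bulky monomeric titanocene reagents are the trans-selective variant. Ring B closes as a seven-membered carbocycle by direct ketyl–ketyl combination of the two chain ends of a 1,7-dialdehyde (no exo/endo alternative), and the ends are held close by the cis-1,2 placement on ring A and by the gem-dimethyl group at C5. The trans relation of O6 and O7 comes from the two separate Cp2(Ph)TiO groups, which avoid each other and cannot bridge one metal, unlike samarium ketyls that give cis diols. The sense relative to C4a and C9a comes from a chair-like seven-ring transition state in which C5 stays equatorial on ring A and both titanoxy groups are pseudo-equatorial, which puts O6 on the face of the ring-fusion hydrogens and O7 on the opposite face (6R,7R). The coupling must outrun ketyl addition to the methylidene group (six-ring), simple reduction, and aldol or ene closure of 12; neither alkene is conjugated or activated, titanium ketyls add poorly to such alkenes, the medium is neutral and aprotic, and slow addition keeps the reaction intramolecular.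

Step 7
Reactants: 14 (4aS,6R,7R,9aR)-3,5,5-trimethyl-9-methylidene-2,4a,5,6,7,8,9,9a-octahydro-1H-benzo[7]annulene-6,7-diol
Product: 15 (4aS,6R,7R,9aR)-3,5,5,9-tetramethyl-2,4a,5,6,7,9a-hexahydro-1H-benzo[7]annulene-6,7-diol
Conditions: chloro[N,N'-bis(3,5-di-tert-butylsalicylidene)ethane-1,2-diaminato]cobalt (3 mol %), PhSiH3 (5 mol %), benzene, rt
Reagents that add atoms: none
Why: Radical alkene isomerisation by metal-hydride hydrogen atom transfer: a cobalt hydride gives H to the methylidene carbon, the tertiary C9 radical returns the accessible C8–H to divalent cobalt rather than the shielded ring-fusion C9a–H, the ring forces the Z geometry, and trisubstituted alkenes are not touched further.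

Step 8
Reactants: 15 (4aS,6R,7R,9aR)-3,5,5,9-tetramethyl-2,4a,5,6,7,9a-hexahydro-1H-benzo[7]annulene-6,7-diol; 16 angelic anhydride
Product: 18 (4aS,6R,7R,9aR)-3,5,5,9-tetramethyl-2,4a,5,6,7,9a-hexahydro-1H-benzo[7]annulene-6,7-diyl bis[(2Z)-2-methylbut-2-enoate], via dilithium dialkoxide 17 (not isolated)
Conditions: LiN(SiMe3)2 (2.3 equiv), THF, −78 °C; 16 (3 equiv), −78 to 0 °C; H2O
Reagents that add atoms: angelic anhydride C/C=C(/C)C(=O)OC(=O)/C(C)=C\C
Why: Acylation of lithium alkoxides with angelic anhydride at low temperature is the stereoconservative way to angelates, reaches the hindered O6 and avoids nucleophilic catalysts that turn Z into E.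

Step 9
Reactants: 18 (4aS,6R,7R,9aR)-3,5,5,9-tetramethyl-2,4a,5,6,7,9a-hexahydro-1H-benzo[7]annulene-6,7-diyl bis[(2Z)-2-methylbut-2-enoate]
Product: 19 (4aS,6R,7R,9aR)-3,5,5,9-tetramethyl-2-oxo-2,4a,5,6,7,9a-hexahydro-1H-benzo[7]annulene-6,7-diyl bis[(2Z)-2-methylbut-2-enoate]
Conditions: Rh2(cap)4 (cap = caprolactamate, 1 mol %), t-BuOOH (70 % in water, 10 equiv), 1,2-dichloroethane, 40 °C
Reagents that add atoms: tert-butyl hydroperoxide CC(C)(C)OO
Why: Dirhodium-catalysed allylic oxidation (peroxyl-radical C–H abstraction, mixed peroxide, ketone): C2 is the only allylic methylene of 18, the other allylic positions are methyl, tertiary or deactivated by an acyloxy group, and the allyl radical is trapped at C2 rather than at C4, which lies next to the hindered C4a.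

**Compound list**

1 | (1S,4R)-p-mentha-2,8-dien-1-ol | CC(=C)[C@@H]1CC[C@](C)(O)C=C1 | starting material
2 | isobutyryl chloride | CC(C)C(=O)Cl | starting material
3 | lithium (1S,4R)-p-mentha-2,8-dien-1-olate | CC(=C)[C@@H]1CC[C@](C)([O-])C=C1.[Li+] | intermediate
4 | (1S,4R)-1-methyl-4-(prop-1-en-2-yl)cyclohex-2-en-1-yl 2-methylpropanoate | CC(=C)[C@@H]1CC[C@](C)(OC(=O)C(C)C)C=C1 | intermediate
5 | lithium enolate of 4 | CC(=C)[C@@H]1CC[C@](C)(OC([O-])=C(C)C)C=C1.[Li+] | intermediate
6 | O-trimethylsilyl ketene acetal of 4 | CC(=C)[C@@H]1CC[C@](C)(OC(O[Si](C)(C)C)=C(C)C)C=C1 | intermediate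
7 | trimethylsilyl ester of 8 | CC(=C)[C@@H]1CCC(C)=C[C@@H]1C(C)(C)C(=O)O[Si](C)(C)C | intermediate
8 | 2-methyl-2-[(1S,6R)-3-methyl-6-(prop-1-en-2-yl)cyclohex-2-en-1-yl]propanoic acid | CC(=C)[C@@H]1CCC(C)=C[C@@H]1C(C)(C)C(=O)O | intermediate
9 | 2-methyl-2-[(1S,6R)-3-methyl-6-(prop-1-en-2-yl)cyclohex-2-en-1-yl]propan-1-ol | CC(=C)[C@@H]1CCC(C)=C[C@@H]1C(C)(C)CO | intermediate
10 | formaldehyde (as paraformaldehyde) | C=O | starting material
11 | 3-[(1R,2S)-2-(1-hydroxy-2-methylpropan-2-yl)-4-methylcyclohex-3-en-1-yl]but-3-en-1-ol | OCCC(=C)[C@@H]1CCC(C)=C[C@@H]1C(C)(C)CO | intermediate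
12 | 3-[(1R,2S)-4-methyl-2-(2-methyl-1-oxopropan-2-yl)cyclohex-3-en-1-yl]but-3-enal | O=CCC(=C)[C@@H]1CCC(C)=C[C@@H]1C(C)(C)C=O | intermediate
13 | bis[phenyltitanocene] pinacolate of 14 (tetravalent titanium) | [O-][C@@H]1CC(=C)[C@@H]2CCC(C)=C[C@@H]2C(C)(C)[C@H]1[O-].[Ti+4].[Ti+4].[cH-]1cccc1.[cH-]1cccc1.[cH-]1cccc1.[cH-]1cccc1.[c-]1ccccc1.[c-]1ccccc1 | intermediate
14 | (4aS,6R,7R,9aR)-3,5,5-trimethyl-9-methylidene-2,4a,5,6,7,8,9,9a-octahydro-1H-benzo[7]annulene-6,7-diol | O[C@@H]1CC(=C)[C@@H]2CCC(C)=C[C@@H]2C(C)(C)[C@H]1O | intermediate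
15 | (4aS,6R,7R,9aR)-3,5,5,9-tetramethyl-2,4a,5,6,7,9a-hexahydro-1H-benzo[7]annulene-6,7-diol | O[C@@H]1C=C(C)[C@@H]2CCC(C)=C[C@@H]2C(C)(C)[C@H]1O | intermediate
16 | angelic anhydride, (2Z)-2-methylbut-2-enoic anhydride | C/C=C(/C)C(=O)OC(=O)/C(C)=C\C | starting material
17 | dilithium dialkoxide of 15 | [O-][C@@H]1C=C(C)[C@@H]2CCC(C)=C[C@@H]2C(C)(C)[C@H]1[O-].[Li+].[Li+] | intermediate
18 | (4aS,6R,7R,9aR)-3,5,5,9-tetramethyl-2,4a,5,6,7,9a-hexahydro-1H-benzo[7]annulene-6,7-diyl bis[(2Z)-2-methylbut-2-enoate] | C/C=C(/C)C(=O)O[C@@H]1C=C(C)[C@@H]2CCC(C)=C[C@@H]2C(C)(C)[C@H]1OC(=O)/C(C)=C\C | intermediate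
19 | (4aS,6R,7R,9aR)-3,5,5,9-tetramethyl-2-oxo-2,4a,5,6,7,9a-hexahydro-1H-benzo[7]annulene-6,7-diyl bis[(2Z)-2-methylbut-2-enoate] | C/C=C(/C)C(=O)O[C@@H]1C=C(C)[C@@H]2CC(=O)C(C)=C[C@@H]2C(C)(C)[C@H]1OC(=O)/C(C)=C\C | target

Total step count: 9. Longest linear sequence: 9 steps (from 1).

**Steps most likely to fail**

1. Step 6 (pinacol closure).
   - What may go wrong: reduction of the hindered C6 aldehyde without coupling, ketyl attack on the methylidene group, or weak control over which diol diastereomer forms.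
   - Fallback: it sets out from 9 and comes back at 18. The carbinol centres are set by reagent control and ring B is closed at C8=C9 by olefin metathesis.
   - Dess–Martin oxidation of 9 would give 2-methyl-2-[(1S,6R)-3-methyl-6-(prop-1-en-2-yl)cyclohex-2-en-1-yl]propanal F1.
   - Brown-type alkoxyallylboration follows, using (Z)-γ-(methoxymethoxy)allylbis(isopinocampheyl)borane of the antipode that leads to the (3R,4R) series. After oxidative work-up it would give the syn product (3R,4R)-4-(methoxymethoxy)-2-methyl-2-[(1S,6R)-3-methyl-6-(prop-1-en-2-yl)cyclohex-2-en-1-yl]hex-5-en-3-ol F2.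
   - Aqueous HCl in THF would free (3R,4R)-2-methyl-2-[(1S,6R)-3-methyl-6-(prop-1-en-2-yl)cyclohex-2-en-1-yl]hex-5-ene-3,4-diol F3.
   - LiN(SiMe3)2 and 16 would give the corresponding bis[(2Z)-2-methylbut-2-enoate] F4.
   - The second-generation Grubbs catalyst in toluene at 80 °C would join the isopropenyl and vinyl groups to give 18.

2. Step 7 (alkene isomerisation).
   - What may go wrong: hydrogen abstraction at the ring-fusion C9a–H, which moves the alkene into the tetrasubstituted position, or stalling of the catalyst.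
   - Fallback: it sets out from 14 and comes back at 15. The alkene is drawn into place by conjugation.
   - Selective oxidation of the less hindered C7 hydroxyl (TEMPO cat., PhI(OAc)2, CH2Cl2) would give (4aS,6R,9aR)-6-hydroxy-3,5,5-trimethyl-9-methylidene-1,2,4a,5,6,8,9,9a-octahydro-7H-benzo[7]annulen-7-one F5.
   - DBU in CH2Cl2 would shift the alkene into conjugation to give (4aS,6R,9aR)-6-hydroxy-3,5,5,9-tetramethyl-1,2,4a,5,6,9a-hexahydro-7H-benzo[7]annulen-7-one F6.
   - Hydroxyl-directed 1,2-reduction with Me4NBH(OAc)3 in MeCN/AcOH at −20 °C delivers hydride from the face of O6 and would give the trans diol 15.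

3. Step 9 (allylic oxidation).
   - What may go wrong: hydrogen abstraction at the tertiary allylic positions, trapping of the allyl radical at C4 with transposition, or radical Z-to-E isomerisation of the angelates.
   - Fallback: it sets out from 18 and comes back at 19. It is a pericyclic route instead of a radical one.
   - SeO2 (cat.) with t-BuOOH in CH2Cl2 proceeds by an ene reaction and a [2,3] shift at the more substituted alkene terminus, and prefers CH2 over CH3. It would give (2R,4aS,6R,7R,9aR)-2-hydroxy-3,5,5,9-tetramethyl-2,4a,5,6,7,9a-hexahydro-1H-benzo[7]annulene-6,7-diyl bis[(2Z)-2-methylbut-2-enoate] F7. The configuration at C2 does not matter.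
   - Dess–Martin oxidation of F7 would give 19.

**Further compounds**

F1 | step 6 | 2-methyl-2-[(1S,6R)-3-methyl-6-(prop-1-en-2-yl)cyclohex-2-en-1-yl]propanal | CC(=C)[C@@H]1CCC(C)=C[C@@H]1C(C)(C)C=O
F2 | step 6 | (3R,4R)-4-(methoxymethoxy)-2-methyl-2-[(1S,6R)-3-methyl-6-(prop-1-en-2-yl)cyclohex-2-en-1-yl]hex-5-en-3-ol | CC(=C)[C@@H]1CCC(C)=C[C@@H]1C(C)(C)[C@@H](O)[C@H](OCOC)C=C
F3 | step 6 | (3R,4R)-2-methyl-2-[(1S,6R)-3-methyl-6-(prop-1-en-2-yl)cyclohex-2-en-1-yl]hex-5-ene-3,4-diol | CC(=C)[C@@H]1CCC(C)=C[C@@H]1C(C)(C)[C@@H](O)[C@H](O)C=C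
F4 | step 6 | (3R,4R)-2-methyl-2-[(1S,6R)-3-methyl-6-(prop-1-en-2-yl)cyclohex-2-en-1-yl]hex-5-ene-3,4-diyl bis[(2Z)-2-methylbut-2-enoate] | CC(=C)[C@@H]1CCC(C)=C[C@@H]1C(C)(C)[C@@H](OC(=O)/C(C)=C\C)[C@H](OC(=O)/C(C)=C\C)C=C
F5 | step 7 | (4aS,6R,9aR)-6-hydroxy-3,5,5-trimethyl-9-methylidene-1,2,4a,5,6,8,9,9a-octahydro-7H-benzo[7]annulen-7-one | O=C1CC(=C)[C@@H]2CCC(C)=C[C@@H]2C(C)(C)[C@H]1O
F6 | step 7 | (4aS,6R,9aR)-6-hydroxy-3,5,5,9-tetramethyl-1,2,4a,5,6,9a-hexahydro-7H-benzo[7]annulen-7-one | O=C1C=C(C)[C@@H]2CCC(C)=C[C@@H]2C(C)(C)[C@H]1O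
F7 | step 9 | (2R,4aS,6R,7R,9aR)-2-hydroxy-3,5,5,9-tetramethyl-2,4a,5,6,7,9a-hexahydro-1H-benzo[7]annulene-6,7-diyl bis[(2Z)-2-methylbut-2-enoate] | C/C=C(/C)C(=O)O[C@@H]1C=C(C)[C@@H]2C[C@@H](O)C(C)=C[C@@H]2C(C)(C)[C@H]1OC(=O)/C(C)=C\C
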